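## Structural features

The target is a heliangolide-type germacranolide: a ten-membered carbocycle (C1–C10) trans-fused through C6 and C7 to a five-membered α-methylene-γ-lactone (C12 carbonyl, ring oxygen on C6, exocyclic C11=C13). The carbocycle holds a Z-trisubstituted C4=C5 alkene (C15 on C4) lying between two allylic oxygens, the C3 methacrylate and the C6 lactone oxygen, and a trans 1,10-epoxide with the C14 methyl on C10. There are six stereocentres: C6 (R), C7 (R) and C8 (R) are contiguous, C1 (R) and C10 (R) are joined in the epoxide and separated from C8 only by the C9 methylene, and C3 (S) stands alone between C2 and the alkene. The fragile groups are the α-methylene lactone (a Michael acceptor), the angelate on C8 (Z to E isomerisation to the tiglate), the methacrylate on C3, and the epoxide in a medium ring (transannular opening under acid). The lactone itself is sensitive to hydride and strong nucleophiles and can migrate to O8 once that hydroxyl is free. The real difficulty is closing the ten-membered ring with control of the C1/C10 geometry, and building the Z C4=C5 alkene, in the presence of this lactone. The key step exploits the fact that C7 is the β-carbon of the lactone, flanked by oxygen-bearing C6 and C8, while the α-carbon C11 carries one extra carbon (C13). That is the pattern left when a C8 acyl anion equivalent adds to C7 of a butenolide that already holds the C6 stereocentre and the enolate is trapped at C11 by a one-carbon electrophile.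

## Logic of the disconnections

32 to 31. The two C–O bonds of the oxirane (C1–O, C10–O) are cut first, because the epoxide is the most acid-sensitive group and 31 has only one electron-rich alkene. Two stereocentres are replaced by one E alkene. The forward step must select C1=C10 over four other alkenes and attack its outer face.

31 to 29 (through 30). The C11=C13 π bond is traced back to a C13–N bond. The Michael acceptor would not survive the nucleophilic, reductive and basic steps before it. The forward step needs quaternisation at nitrogen only and an elimination mild enough for both unsaturated esters.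

29 to 28 to 27 to 26 to 25. The acyl C–O bonds at O8 and O3 are cut. Unsaturated esters would be leaving groups β to the carbonyls of 22 and would not tolerate reductive coupling. This leaves two alcohols masked by silyl groups of different lability. The forward steps must unmask O3 before O8 and keep the Z geometry of the C8 acyl group.

25 to 24 to 23. The C1=C10 π bond is traced back to the two C–O bonds of a trans 1,10-diol. A stereospecific syn elimination turns either trans diol into the E alkene, so the ring closure only has to be trans-selective. The demand is a cyclic thionocarbonate on a tertiary/secondary diol and a mild fragmentation.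

23 to 22. The C1–C10 σ bond is cut. It is the one ring bond whose two ends can both be carbonyl carbons that the fragments deliver. The ring opens to a chain in which C3, C6, C7 and C8 are already set. The forward step is an intramolecular reductive coupling at high dilution that must leave the lactone alone.

22 to 21 to 20 to 19 to 18. The C1 aldehyde is traced to a terminal alkene (one carbon excised), O3–Si is cut, and the C10 ketone is traced to its dioxolane. The aldehyde is thereby latent through the acid step and the silylation. The cleavage must pick the monosubstituted alkene over C4=C5, and the ketal must be opened before the acid-labile O3 silyl group is put on.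

18 to 17. C2–C3 is cut. A reagent-controlled allylboration sets C3 independently of the remote centres and brings C1 and C2 with C1 latent as an alkene. The demand is enantioface control by the reagent.

17 to 16. C3–C4 is cut at the formyl carbon. C3 enters at the aldehyde oxidation level, so no hydride reagent ever meets the lactone. The carbonylation must retain the alkene geometry.

16 to 15 to 14 to 13 to 12. C4=C5 is cut. An iodo-olefination brings C4, C15 and the handle for C3 in one step. It must be Z-selective and must not epimerise C6. Before it, O8 is silylated, O5 is unmasked and C5 is oxidised.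

12 to 11 to 10. The C8–H bond is cut, and the C8 carbonyl is traced to the dithiane. The forward steps are a near-neutral dethioacetalisation and a hydride delivery whose face is chosen by the reagent.

10 to 2 + 6 + 7 (through 8 and 9). C7–C8 and C11–C13 are cut in one operation. This separates the C5–C7/C11–C12 lactone piece, the C8–C10/C14 acyl anion piece and C13. The forward step needs 1,4- over 1,2-addition, attack anti to the C6 substituent, and alkylation anti to the new C7 substituent.

2 to 1, and 6 to 5 to 3 + 4. The O–Si bond, the two ketal C–O bonds and the two C–S bonds are cut. All are standard protecting-group operations on commercial materials.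

## Other disconnections considered

Alternative 1: The cut is C2–C3 with re-formation of C5–C10, so the ten-membered ring is traced to a six-membered carbinol bearing an isopropenyl group on the carbinol carbon and a vinyl group on the neighbouring quaternary carbon. Forward, the potassium alkoxide (KH, crown ether) would undergo an anionic oxy-Cope [3,3] shift and the C5 enolate would be captured as enol triflate A1.
- In favour: the ring arises by ring expansion, without high dilution; on ring formation this alternative is better than the chosen plan. The 1(10)E and ring-cis C4=C5 geometries follow from the transition-state geometry. C6, C7 and C8 are set on a six-membered ring, where relative control is at least equal to the reagent control used at C8 here.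
- Against: A1 has no oxygen at C3, so a late allylic oxidation must choose C3 among several allylic positions and the correct face. C5 carries a triflate that must be reduced. C12 is still an isopropenyl carbon that must be oxidised and lactonised onto O6. The epoxide and both esters also remain.
- Comparison: the mechanism is concerted and stereospecific, against a polar three-component union. A1 is closer to the target in ring size but further in oxidation pattern. The chosen plan has C12, C13 and every oxygen except the epoxide in place before ring closure, and should need fewer late oxidations on a sensitive medium ring.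

Alternative 2: The cut is C4=C5, made inside a temporary seven-membered dioxasilacycle that ties the C3 and C6 allylic oxygens through a diisopropylsilylene group. Forward, the second-generation Grubbs catalyst would close this ring between the C4 isopropenyl and C5 vinyl groups to give A2.
- In favour: the small ring enforces the Z geometry, which is a better solution to the C4=C5 problem than the iodo-olefination of the chosen plan. The union of a C1–C4 and a C5–C10 fragment is as convergent as the chosen three-component step.
- Against: the metathesis must form a trisubstituted alkene between two branched allylic centres. The mixed silylene has to be built stepwise from two different secondary alcohols. A2 has no lactone yet (C12 is a benzyl ether, C13 is absent). C7 and C8 must be made by open-chain stereocontrol.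
- Comparison: the ten-membered ring still has to be closed at C1–C10 from a C10 ketal and a masked C1, so this alternative is equal to the chosen plan on the hardest step. The extra protecting groups and the late lactone and methylene construction should make it longer.

Alternative 3: The cut is C5–C6 together with the lactone C–O bond. Forward, CrCl2 with catalytic NiCl2 would turn a C5 Z-vinyl iodide into an alkenylchromium species that adds to a C6 aldehyde, closes the ring, and lets the C6 alkoxide lactonise onto the C12 methyl ester to give A3.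
- In favour: ring closure and lactone formation occur in one operation, and the shorter endgame after A3 is better than the chosen plan. The 1(10)E alkene is made beforehand in an open chain, which is also better than the diol/elimination detour here. The chemoselectivity of the organochromium reagent toward esters equals that needed in the pinacol step.
- Against: C6 is created during the macrocyclisation, and its sense depends on the conformation of the forming ring, whereas the chosen plan takes C6 from the chiral pool. The aldehyde is α-branched at C7 with a β-silyloxy group on C8, so epimerisation and elimination threaten. A wrong C6 epimer would not give the trans lactone. C13 must still be added to the macrocyclic lactone, which is comparable to the amine unmasking here.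
- Comparison: the open-chain precursor of A3 needs three stereocentres (C3, C7, C8), a Z-iodoalkene and an E trisubstituted alkene in a linear sequence. The overall length should therefore be similar, with the stereochemical risk at C6 against the geometric risk at C1/C10.

Key step: step 4

Remarks on the chemistry:
- Germacrane numbering (C1–C15) is used for every intermediate. The letters R/S at C6 and C7 change along the route only because substituent priorities change, not because the geometry changes.
- A check of the fragment structures against the target revealed no error of constitution or configuration. The S centre of the butenolide becomes C6 (R in the target by a priority change), and the trans,trans lactone carries C7 and C11 as required.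
- Three design changes were made. The silyl group of fragment A is tert-butyldimethylsilyl, so it can be removed beside a secondary silyl ether. The dithiane of fragment B is made before the dioxolane. Steps with acid use more than one equivalent because the dimethylamino group takes up the first.
- (−)-B-Allyldiisopinocampheylborane (from (+)-α-pinene), (S)-2-methyl-CBS-oxazaborolidine, TiCl3(DME)1.5, angelic acid and 1,3-dimethyl-2-phenyl-1,3,2-diazaphospholidine are taken as commercial reagents.

## Steps

Step 1
Reactants: 1 (S)-5-(hydroxymethyl)furan-2(5H)-one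
Product: 2 (S)-5-[(tert-butyldimethylsilyloxy)methyl]furan-2(5H)-one (fragment A)
Conditions: TBSCl, imidazole, CH2Cl2, 0 °C → rt
Reagents that add atoms: tert-butyldimethylsilyl chloride, C[Si](C)(Cl)C(C)(C)C
Why: Silylation of a primary alcohol with a silyl chloride and imidazole leaves the stereocentre untouched. The silyl ether is bulky enough to shield one face of the butenolide and, being primary, can later be cleaved beside a hindered secondary silyl ether.

Step 2
Reactants: 3 4,4-dimethoxybutan-2-one; 4 propane-1,3-dithiol
Product: 5 1-(1,3-dithian-2-yl)propan-2-one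
Conditions: BF3·OEt2 (cat.), CH2Cl2, −20 → 0 °C
Reagents that add atoms: none
Why: Lewis acid-mediated transthioacetalisation: the β-keto acetal ionises, or loses methanol to the β-methoxy enone which takes up the dithiol by conjugate addition, so the aldehyde-level carbon reacts and the ketone stays free. One equivalent of dithiol at low temperature limits dithioketal formation.

Step 3
Reactants: 5 1-(1,3-dithian-2-yl)propan-2-one
Product: 6 2-[(2-methyl-1,3-dioxolan-2-yl)methyl]-1,3-dithiane (fragment B)
Conditions: HOCH2CH2OH, p-TsOH (cat.), benzene, reflux (Dean–Stark)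
Reagents that add atoms: ethylene glycol, OCCO
Why: Acid-catalysed ketalisation with azeotropic removal of water; the dithiane is stable to it. Making the dioxolane after the dithiane avoids the competition between two O,O-acetals that the reverse order would create.

Step 4
Reactants: 6 fragment B; 2 fragment A; 7 N,N-dimethylmethyleneiminium iodide (Eschenmoser's salt)
Product: 10 (3R,4S,5S)-5-[(tert-butyldimethylsilyloxy)methyl]-3-[(dimethylamino)methyl]-4-{2-[(2-methyl-1,3-dioxolan-2-yl)methyl]-1,3-dithian-2-yl}dihydrofuran-2(3H)-one, via lithiated dithiane 8 (not isolated), via lithium lactone enolate 9 (not isolated)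
Conditions: 6, t-BuLi, THF–HMPA (10:1; DMPU as substitute), −78 °C; then 2, −78 °C; then 7, −78 → 0 °C
Reagents that add atoms: none
Why: t-BuLi removes the C8 proton of 6; the sulfur-stabilised carbanion 8, separated from lithium by the polar additive, adds to C7 of butenolide 2 in the 1,4 sense, and the lithium enolate 9 is C-alkylated at C11 by the iminium ion of 7 (Mannich reaction). The closest known reaction type is the tandem conjugate addition of a lithiated 1,3-dithiane to a 2(5H)-furanone with electrophilic trapping of the enolate. No ring is closed; two skeletal bonds (C7–C8, C11–C13) and two stereocentres (C7, C11) are formed. At C7 the nucleophile approaches the planar butenolide anti to the C6 silyloxymethyl group, which gives the 6,7-trans lactone. At C11 the iminium ion approaches the enolate face anti to the very bulky C7 dithianyl group, which gives the 7,11-trans arrangement; this centre is later destroyed. The step needs 1,4- over 1,2-addition and over γ-deprotonation; the solvent-separated ion pair, the low temperature and the low carbonyl electrophilicity of a lactone should secure this. C-Alkylation must outrun proton transfer, for which an excess of the preformed, highly electrophilic iminium salt is used. The ketal oxygens sit two carbons from the carbanion, so β-elimination of alkoxide from 8 is not possible.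

Step 5
Reactants: 10 key-step lactone with C8 dithiane
Product: 11 (3R,4S,5S)-5-[(tert-butyldimethylsilyloxy)methyl]-3-[(dimethylamino)methyl]-4-[2-(2-methyl-1,3-dioxolan-2-yl)acetyl]dihydrofuran-2(3H)-one (C8 ketone)
Conditions: Hg(ClO4)2, CaCO3, THF–H2O (5:1), 0 °C → rt
Reagents that add atoms: water, O
Why: Dithiane hydrolysis: thiophilic divalent mercury cleaves the C–S bonds and water supplies the carbonyl oxygen, while CaCO3 keeps the medium near neutral so that the dioxolane and the silyl ether survive. The ring C6–O bond is orthogonal to the enol π system at C7, so β-elimination of the lactone oxygen is stereoelectronically slow.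

Step 6
Reactants: 11 C8 ketone
Product: 12 (3R,4R,5S)-5-[(tert-butyldimethylsilyloxy)methyl]-3-[(dimethylamino)methyl]-4-[(1R)-1-hydroxy-2-(2-methyl-1,3-dioxolan-2-yl)ethyl]dihydrofuran-2(3H)-one (8R alcohol)
Conditions: (S)-2-methyl-CBS-oxazaborolidine (1 equiv), catecholborane, toluene, −78 → −40 °C; MeOH
Reagents that add atoms: none
Why: CBS reduction: the ketone binds the catalyst boron anti to its larger substituent, the branched ring carbon C7, and hydride is delivered to the face that gives the 8R alcohol, in the same sense as (R)-alcohols from aryl methyl ketones with the (S)-catalyst. Reagent control is chosen because the two ring carbons flanking C7 are too alike for reliable substrate control; lactone and ketal are inert to catecholborane at this temperature.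

Step 7
Reactants: 12 8R alcohol
Product: 13 (3R,4S,5S)-4-[(1R)-1-(tert-butyldimethylsilyloxy)-2-(2-methyl-1,3-dioxolan-2-yl)ethyl]-5-[(tert-butyldimethylsilyloxy)methyl]-3-[(dimethylamino)methyl]dihydrofuran-2(3H)-one
Conditions: TBSOTf, 2,6-lutidine, CH2Cl2, −78 → 0 °C
Reagents that add atoms: tert-butyldimethylsilyl trifluoromethanesulfonate, C[Si](C)(OS(=O)(=O)C(F)(F)F)C(C)(C)C
Why: Silylation of a hindered secondary alcohol with a silyl triflate and a hindered base. Immediate protection of O8 prevents migration of the lactone from O6 to O8.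

Step 8
Reactants: 13 bis-silyl ether
Product: 14 (3R,4S,5S)-4-[(1R)-1-(tert-butyldimethylsilyloxy)-2-(2-methyl-1,3-dioxolan-2-yl)ethyl]-3-[(dimethylamino)methyl]-5-(hydroxymethyl)dihydrofuran-2(3H)-one
Conditions: HF·pyridine, pyridine, THF, 0 °C
Reagents that add atoms: none
Why: Selective desilylation by steric access: the primary O5 ether is cleaved, while the secondary O8 ether, flanked by the ring and a neopentyl-type methylene, should remain. The dioxolane is stable to pyridine-buffered HF.

Step 9
Reactants: 14 primary alcohol
Product: 15 (2S,3S,4R)-3-[(1R)-1-(tert-butyldimethylsilyloxy)-2-(2-methyl-1,3-dioxolan-2-yl)ethyl]-4-[(dimethylamino)methyl]-5-oxotetrahydrofuran-2-carbaldehyde (C5 aldehyde)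
Conditions: Dess–Martin periodinane, NaHCO3, CH2Cl2, 0 °C → rt; used crude
Reagents that add atoms: none
Why: Dess–Martin oxidation under buffered, non-basic conditions should give the α-acyloxy aldehyde without epimerisation at C6.

Step 10
Reactants: 15 C5 aldehyde
Product: 16 (3R,4S,5S)-4-[(1R)-1-(tert-butyldimethylsilyloxy)-2-(2-methyl-1,3-dioxolan-2-yl)ethyl]-3-[(dimethylamino)methyl]-5-[(1Z)-2-iodoprop-1-en-1-yl]dihydrofuran-2(3H)-one (Z-vinyl iodide)
Conditions: EtPPh3I, n-BuLi, THF, 0 °C; I2, −78 °C; NaN(SiMe3)2, −78 °C; then 15, −78 → −20 °C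
Reagents that add atoms: ethyltriphenylphosphonium iodide, CC[P+](c1ccccc1)(c1ccccc1)c1ccccc1.[I-]; iodine, II
Why: Stork–Zhao-type Wittig olefination with an α-iodo ylide: kinetic cis-selective oxaphosphetane formation places iodine cis to the C6 substituent and gives the Z-iodoalkene, and the ylide attacks the aldehyde far faster than the lactone at −78 °C. A vinyl iodide is preferred to a Z-enoate because it reaches the C3 aldehyde without a hydride reagent, which the lactone would not tolerate.

Step 11
Reactants: 16 Z-vinyl iodide
Product: 17 (2Z)-3-{(2R,3S,4R)-3-[(1R)-1-(tert-butyldimethylsilyloxy)-2-(2-methyl-1,3-dioxolan-2-yl)ethyl]-4-[(dimethylamino)methyl]-5-oxotetrahydrofuran-2-yl}-2-methylprop-2-enal (Z-enal)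
Conditions: Pd(PPh3)4 (cat.), CO (1–3 atm), Bu3SnH (slow addition), THF, 50 °C
Reagents that add atoms: carbon monoxide, [C-]#[O+]
Why: Palladium-catalysed reductive carbonylation (formylation) of a vinyl iodide: oxidative addition of zerovalent palladium with retention, CO insertion and hydride transfer from tin give the Z-enal. Slow addition of the tin hydride suppresses direct reduction of the iodide.

Step 12
Reactants: 17 Z-enal
Product: 18 (3R,4S,5R)-4-[(1R)-1-(tert-butyldimethylsilyloxy)-2-(2-methyl-1,3-dioxolan-2-yl)ethyl]-3-[(dimethylamino)methyl]-5-[(1Z,3S)-3-hydroxy-2-methylhexa-1,5-dien-1-yl]dihydrofuran-2(3H)-one (3S homoallylic alcohol)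
Conditions: (−)-Ipc2B(allyl) (from (+)-α-pinene), Et2O, −78 °C; then HOCH2CH2NH2, rt
Reagents that add atoms: (−)-B-allyldiisopinocampheylborane, C=CCB([C@H]1[C@H](C)[C@H]2C[C@@H](C1)C2(C)C)[C@H]1[C@H](C)[C@H]2C[C@@H](C1)C2(C)C
Why: Brown asymmetric allylboration through a chair six-membered transition state: the reagent from (+)-α-pinene adds to the Si face of aldehydes, which for this α-methyl enal corresponds to the 3S alcohol. Control is by the reagent, since the nearest stereocentre (C6) is remote, and the non-oxidative ethanolamine work-up spares the amine and the lactone.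

Step 13
Reactants: 18 3S homoallylic alcohol
Product: 19 (3R,4S,5R)-4-[(1R)-1-(tert-butyldimethylsilyloxy)-3-oxobutyl]-3-[(dimethylamino)methyl]-5-[(1Z,3S)-3-hydroxy-2-methylhexa-1,5-dien-1-yl]dihydrofuran-2(3H)-one (C10 methyl ketone)
Conditions: PPTS (2 equiv), acetone–H2O (10:1), 55 °C
Reagents that add atoms: water, O
Why: Acid-catalysed hydrolysis of the dioxolane; the second equivalent of PPTS is needed because the dimethylamino group takes up the first. The medium is mild enough for the secondary silyl ether, and the step is placed before the acid-labile triethylsilyl group is introduced.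

Step 14
Reactants: 19 C10 methyl ketone
Product: 20 (3R,4S,5R)-4-[(1R)-1-(tert-butyldimethylsilyloxy)-3-oxobutyl]-3-[(dimethylamino)methyl]-5-[(1Z,3S)-2-methyl-3-(triethylsilyloxy)hexa-1,5-dien-1-yl]dihydrofuran-2(3H)-one
Conditions: TESCl, imidazole, DMAP (cat.), CH2Cl2, 0 °C → rt
Reagents that add atoms: chlorotriethylsilane, CC[Si](Cl)(CC)CC
Why: Silylation of the allylic secondary alcohol; the triethylsilyl ether is a poor leaving group β to the future C1 aldehyde and can later be cleaved beside the O8 tert-butyldimethylsilyl ether.

Step 15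
Reactants: 20 triethylsilyl ether
Product: 22 (3S,4Z)-5-{(2R,3S,4R)-3-[(1R)-1-(tert-butyldimethylsilyloxy)-3-oxobutyl]-4-[(dimethylamino)methyl]-5-oxotetrahydrofuran-2-yl}-4-methyl-3-(triethylsilyloxy)pent-4-enal (keto aldehyde), via vicinal diol 21 (not isolated)
Conditions: OsO4 (cat.), NaIO4, 2,6-lutidine, dioxane–H2O (3:1), rt
Reagents that add atoms: osmium tetroxide, O=[Os](=O)(=O)=O; sodium periodate, [Na+].[O-]I(=O)(=O)=O
Why: Lemieux–Johnson cleavage: OsO4 dihydroxylates the monosubstituted terminal alkene much faster than the hindered C4=C5 alkene with its two allylic oxygens, and NaIO4 cleaves the diol 21. The lutidine buffer protects the triethylsilyl ether and the β-silyloxy aldehyde.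

Step 16
Reactants: 22 keto aldehyde
Product: 23 (1R,3S,6R,7S,8R,10R,11R)-8-(tert-butyldimethylsilyloxy)-13-(dimethylamino)-1,10-dihydroxy-3-(triethylsilyloxy)germacr-4Z-en-12,6-olide (trans 1,10-diol)
Conditions: TiCl3(DME)1.5, Zn–Cu, DME, 25 °C, slow addition of 22 (high dilution); aq. K2CO3
Reagents that add atoms: none
Why: McMurry-type pinacol coupling: low-valent titanium reduces both carbonyls to titanium-bound ketyls that couple within the molecule, slow addition favours cyclisation, and at 25 °C the reaction stops at the diol and leaves the lactone alone. In a ten-membered ring the two titanium-bound oxygens are expected to lie anti, giving a trans diol. Either trans diol leads to the same alkene in steps 17 and 18, so only the trans preference matters; the 1R,10R isomer is drawn.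

Step 17
Reactants: 23 trans 1,10-diol
Product: 24 (1R,3S,6R,7S,8R,10R,11R)-8-(tert-butyldimethylsilyloxy)-13-(dimethylamino)-1,10-(thiocarbonyldioxy)-3-(triethylsilyloxy)germacr-4Z-en-12,6-olide (cyclic thionocarbonate)
Conditions: 1,1'-thiocarbonyldiimidazole, DMAP (cat.), toluene, 90 °C
Reagents that add atoms: 1,1'-thiocarbonyldiimidazole, S=C(n1ccnc1)n1ccnc1
Why: Thiocarbonylation of a 1,2-diol: the secondary O1 is acylated first and the tertiary O10 closes the five-membered ring, which a trans diol on a ten-membered carbocycle can span.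

Step 18
Reactants: 24 cyclic thionocarbonate
Product: 25 (3S,6R,7S,8R,11R)-8-(tert-butyldimethylsilyloxy)-13-(dimethylamino)-3-(triethylsilyloxy)germacra-1(10)E,4Z-dien-12,6-olide
Conditions: 1,3-dimethyl-2-phenyl-1,3,2-diazaphospholidine, THF, 40 °C
Reagents that add atoms: none
Why: Corey–Winter olefination in its diazaphospholidine variant: desulfurisation to the carbene and concerted syn loss of CO2 are stereospecific, so the trans thionocarbonate gives the 1(10)E alkene. At 40 °C the Mannich base and the 1(10)E,4Z-diene should be stable.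

Step 19
Reactants: 25 bis-silylated 1(10)E,4Z-diene
Product: 26 (3S,6R,7S,8R,11R)-8-(tert-butyldimethylsilyloxy)-13-(dimethylamino)-3-hydroxygermacra-1(10)E,4Z-dien-12,6-olide
Conditions: HF·pyridine, pyridine, THF, 0 °C
Reagents that add atoms: none
Why: Selective desilylation: buffered HF cleaves the triethylsilyl ether much faster than the hindered tert-butyldimethylsilyl ether, and the buffered medium should not protonate the C1=C10 alkene.

Step 20
Reactants: 26 C3 alcohol
Product: 27 (3S,6R,7S,8R,11R)-8-(tert-butyldimethylsilyloxy)-13-(dimethylamino)-3-(methacryloyloxy)germacra-1(10)E,4Z-dien-12,6-olide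
Conditions: methacrylic anhydride, Et3N, DMAP (cat.), CH2Cl2, 0 °C → rt
Reagents that add atoms: methacrylic anhydride, C=C(C)C(=O)OC(=O)C(C)=C
Why: DMAP-catalysed acylation of the only free hydroxyl; O8 is still silylated, so the two esters cannot be interchanged.

Step 21
Reactants: 27 C3 methacrylate
Product: 28 (3S,6R,7R,8R,11R)-13-(dimethylamino)-8-hydroxy-3-(methacryloyloxy)germacra-1(10)E,4Z-dien-12,6-olide
Conditions: TBAF, AcOH (1:1), THF, rt
Reagents that add atoms: none
Why: Fluoride desilylation buffered with acetic acid removes the remaining secondary silyl ether without touching the methacrylate, the lactone or the alkenes.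

Step 22
Reactants: 28 C8 alcohol
Product: 29 (3S,6R,7R,8R,11R)-8-(angeloyloxy)-13-(dimethylamino)-3-(methacryloyloxy)germacra-1(10)E,4Z-dien-12,6-olide
Conditions: angelic acid, 2,4,6-trichlorobenzoyl chloride, Et3N, toluene, rt; then 28, toluene, 75 °C
Reagents that add atoms: angelic acid, C/C=C(/C)C(=O)O
Why: Yamaguchi-type esterification through the preformed mixed anhydride, which is attacked at the less hindered angeloyl carbonyl. Leaving out the nucleophilic catalyst and strong base avoids Z to E isomerisation to the tiglate, and 75 °C is well below the temperature at which a 1(10)E,4Z-diene would undergo Cope rearrangement.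

Step 23
Reactants: 29 amino diester
Product: 31 (3S,6R,7R,8R)-8-(angeloyloxy)-3-(methacryloyloxy)germacra-1(10)E,4Z,11(13)-trien-12,6-olide, via trimethylammonium iodide 30 (not isolated)
Conditions: MeI, THF, rt; then aq. NaHCO3, CH2Cl2, rt
Reagents that add atoms: none
Why: Exhaustive N-methylation gives the quaternary salt 30, and mild base removes the acidic C11 proton so that trimethylamine is eliminated (E1cB elimination of a Mannich base) and the C11=C13 methylene is formed. Esters and alkenes are inert to MeI and NaHCO3.

Step 24
Reactants: 31 triene lactone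
Product: 32 (1R,3S,6R,7R,8R,10R)-8-(angeloyloxy)-1,10-epoxy-3-(methacryloyloxy)germacra-4Z,11(13)-dien-12,6-olide (CNP0294228.1)
Conditions: mCPBA, NaHCO3, CH2Cl2, 0 °C
Reagents that add atoms: 3-chloroperoxybenzoic acid, OOC(=O)c1cccc(Cl)c1
Why: Prilezhaev epoxidation: the peracid should react with the only electron-rich alkene, the unconjugated trisubstituted C1=C10 bond, because the three conjugated alkenes and the C4=C5 bond with two allylic acyloxy groups are deactivated. Syn addition to the E alkene gives the trans epoxide, and attack on the outer face of the ring conformer with C14 on the β side is expected to set 1R,10R.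

## Compound list

1 | (S)-5-(hydroxymethyl)furan-2(5H)-one | O=C1C=C[C@@H](CO)O1 | starting material
2 | (S)-5-[(tert-butyldimethylsilyloxy)methyl]furan-2(5H)-one (fragment A) | O=C1C=C[C@@H](CO[Si](C)(C)C(C)(C)C)O1 | intermediate
3 | 4,4-dimethoxybutan-2-one | CC(=O)CC(OC)OC | starting material
4 | propane-1,3-dithiol | SCCCS | starting material
5 | 1-(1,3-dithian-2-yl)propan-2-one | CC(=O)CC1SCCCS1 | intermediate
6 | 2-[(2-methyl-1,3-dioxolan-2-yl)methyl]-1,3-dithiane (fragment B) | CC1(CC2SCCCS2)OCCO1 | intermediate
7 | N,N-dimethylmethyleneiminium iodide (Eschenmoser's salt) | C=[N+](C)C.[I-] | starting material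
8 | 2-lithio-2-[(2-methyl-1,3-dioxolan-2-yl)methyl]-1,3-dithiane | [Li]C1(CC2(C)OCCO2)SCCCS1 | intermediate (not isolated)
9 | lithium (4S,5S)-5-[(tert-butyldimethylsilyloxy)methyl]-4-{2-[(2-methyl-1,3-dioxolan-2-yl)methyl]-1,3-dithian-2-yl}-4,5-dihydrofuran-2-olate | [Li]OC1=C[C@H](C2(CC3(C)OCCO3)SCCCS2)[C@@H](CO[Si](C)(C)C(C)(C)C)O1 | intermediate (not isolated)
10 | (3R,4S,5S)-5-[(tert-butyldimethylsilyloxy)methyl]-3-[(dimethylamino)methyl]-4-{2-[(2-methyl-1,3-dioxolan-2-yl)methyl]-1,3-dithian-2-yl}dihydrofuran-2(3H)-one | O=C1[C@@H](CN(C)C)[C@H](C2(CC3(C)OCCO3)SCCCS2)[C@@H](CO[Si](C)(C)C(C)(C)C)O1 | intermediate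
11 | (3R,4S,5S)-5-[(tert-butyldimethylsilyloxy)methyl]-3-[(dimethylamino)methyl]-4-[2-(2-methyl-1,3-dioxolan-2-yl)acetyl]dihydrofuran-2(3H)-one | O=C1[C@@H](CN(C)C)[C@H](C(=O)CC2(C)OCCO2)[C@@H](CO[Si](C)(C)C(C)(C)C)O1 | intermediate
12 | (3R,4R,5S)-5-[(tert-butyldimethylsilyloxy)methyl]-3-[(dimethylamino)methyl]-4-[(1R)-1-hydroxy-2-(2-methyl-1,3-dioxolan-2-yl)ethyl]dihydrofuran-2(3H)-one | O=C1[C@@H](CN(C)C)[C@H]([C@H](O)CC2(C)OCCO2)[C@@H](CO[Si](C)(C)C(C)(C)C)O1 | intermediate
13 | (3R,4S,5S)-4-[(1R)-1-(tert-butyldimethylsilyloxy)-2-(2-methyl-1,3-dioxolan-2-yl)ethyl]-5-[(tert-butyldimethylsilyloxy)methyl]-3-[(dimethylamino)methyl]dihydrofuran-2(3H)-one | O=C1[C@@H](CN(C)C)[C@H]([C@H](O[Si](C)(C)C(C)(C)C)CC2(C)OCCO2)[C@@H](CO[Si](C)(C)C(C)(C)C)O1 | intermediate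
14 | (3R,4S,5S)-4-[(1R)-1-(tert-butyldimethylsilyloxy)-2-(2-methyl-1,3-dioxolan-2-yl)ethyl]-3-[(dimethylamino)methyl]-5-(hydroxymethyl)dihydrofuran-2(3H)-one | O=C1[C@@H](CN(C)C)[C@H]([C@H](O[Si](C)(C)C(C)(C)C)CC2(C)OCCO2)[C@@H](CO)O1 | intermediate
15 | (2S,3S,4R)-3-[(1R)-1-(tert-butyldimethylsilyloxy)-2-(2-methyl-1,3-dioxolan-2-yl)ethyl]-4-[(dimethylamino)methyl]-5-oxotetrahydrofuran-2-carbaldehyde | O=C1[C@@H](CN(C)C)[C@H]([C@H](O[Si](C)(C)C(C)(C)C)CC2(C)OCCO2)[C@@H](C=O)O1 | intermediate
16 | (3R,4S,5S)-4-[(1R)-1-(tert-butyldimethylsilyloxy)-2-(2-methyl-1,3-dioxolan-2-yl)ethyl]-3-[(dimethylamino)methyl]-5-[(1Z)-2-iodoprop-1-en-1-yl]dihydrofuran-2(3H)-one | O=C1[C@@H](CN(C)C)[C@H]([C@H](O[Si](C)(C)C(C)(C)C)CC2(C)OCCO2)[C@@H](/C=C(\I)C)O1 | intermediate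
17 | (2Z)-3-{(2R,3S,4R)-3-[(1R)-1-(tert-butyldimethylsilyloxy)-2-(2-methyl-1,3-dioxolan-2-yl)ethyl]-4-[(dimethylamino)methyl]-5-oxotetrahydrofuran-2-yl}-2-methylprop-2-enal | O=C1[C@@H](CN(C)C)[C@H]([C@H](O[Si](C)(C)C(C)(C)C)CC2(C)OCCO2)[C@@H](/C=C(\C=O)C)O1 | intermediate
18 | (3R,4S,5R)-4-[(1R)-1-(tert-butyldimethylsilyloxy)-2-(2-methyl-1,3-dioxolan-2-yl)ethyl]-3-[(dimethylamino)methyl]-5-[(1Z,3S)-3-hydroxy-2-methylhexa-1,5-dien-1-yl]dihydrofuran-2(3H)-one | O=C1[C@@H](CN(C)C)[C@H]([C@H](O[Si](C)(C)C(C)(C)C)CC2(C)OCCO2)[C@@H](/C=C(\[C@@H](O)CC=C)C)O1 | intermediate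
19 | (3R,4S,5R)-4-[(1R)-1-(tert-butyldimethylsilyloxy)-3-oxobutyl]-3-[(dimethylamino)methyl]-5-[(1Z,3S)-3-hydroxy-2-methylhexa-1,5-dien-1-yl]dihydrofuran-2(3H)-one | O=C1[C@@H](CN(C)C)[C@H]([C@H](O[Si](C)(C)C(C)(C)C)CC(C)=O)[C@@H](/C=C(\[C@@H](O)CC=C)C)O1 | intermediate
20 | (3R,4S,5R)-4-[(1R)-1-(tert-butyldimethylsilyloxy)-3-oxobutyl]-3-[(dimethylamino)methyl]-5-[(1Z,3S)-2-methyl-3-(triethylsilyloxy)hexa-1,5-dien-1-yl]dihydrofuran-2(3H)-one | O=C1[C@@H](CN(C)C)[C@H]([C@H](O[Si](C)(C)C(C)(C)C)CC(C)=O)[C@@H](/C=C(\[C@@H](O[Si](CC)(CC)CC)CC=C)C)O1 | intermediate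
21 | (3R,4S,5R)-4-[(1R)-1-(tert-butyldimethylsilyloxy)-3-oxobutyl]-3-[(dimethylamino)methyl]-5-[(1Z,3S)-5,6-dihydroxy-2-methyl-3-(triethylsilyloxy)hex-1-en-1-yl]dihydrofuran-2(3H)-one (both epimers at the new carbinol carbon) | O=C1[C@@H](CN(C)C)[C@H]([C@H](O[Si](C)(C)C(C)(C)C)CC(C)=O)[C@@H](/C=C(\[C@@H](O[Si](CC)(CC)CC)CC(O)CO)C)O1 | intermediate (not isolated)
22 | (3S,4Z)-5-{(2R,3S,4R)-3-[(1R)-1-(tert-butyldimethylsilyloxy)-3-oxobutyl]-4-[(dimethylamino)methyl]-5-oxotetrahydrofuran-2-yl}-4-methyl-3-(triethylsilyloxy)pent-4-enal | O=C1[C@@H](CN(C)C)[C@H]([C@H](O[Si](C)(C)C(C)(C)C)CC(C)=O)[C@@H](/C=C(\[C@@H](O[Si](CC)(CC)CC)CC=O)C)O1 | intermediate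
23 | (1R,3S,6R,7S,8R,10R,11R)-8-(tert-butyldimethylsilyloxy)-13-(dimethylamino)-1,10-dihydroxy-3-(triethylsilyloxy)germacr-4Z-en-12,6-olide | CC[Si](CC)(CC)O[C@H]1C[C@@H](O)[C@](C)(O)C[C@@H](O[Si](C)(C)C(C)(C)C)[C@H]2[C@H](CN(C)C)C(=O)O[C@@H]2/C=C\1C | intermediate
24 | (1R,3S,6R,7S,8R,10R,11R)-8-(tert-butyldimethylsilyloxy)-13-(dimethylamino)-1,10-(thiocarbonyldioxy)-3-(triethylsilyloxy)germacr-4Z-en-12,6-olide | CC[Si](CC)(CC)O[C@H]1C[C@H]3OC(=S)O[C@]3(C)C[C@@H](O[Si](C)(C)C(C)(C)C)[C@H]2[C@H](CN(C)C)C(=O)O[C@@H]2/C=C\1C | intermediate
25 | (3S,6R,7S,8R,11R)-8-(tert-butyldimethylsilyloxy)-13-(dimethylamino)-3-(triethylsilyloxy)germacra-1(10)E,4Z-dien-12,6-olide | CC[Si](CC)(CC)O[C@H]1C/C=C(C)/C[C@@H](O[Si](C)(C)C(C)(C)C)[C@H]2[C@H](CN(C)C)C(=O)O[C@@H]2/C=C\1C | intermediate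
26 | (3S,6R,7S,8R,11R)-8-(tert-butyldimethylsilyloxy)-13-(dimethylamino)-3-hydroxygermacra-1(10)E,4Z-dien-12,6-olide | O[C@H]1C/C=C(C)/C[C@@H](O[Si](C)(C)C(C)(C)C)[C@H]2[C@H](CN(C)C)C(=O)O[C@@H]2/C=C\1C | intermediate
27 | (3S,6R,7S,8R,11R)-8-(tert-butyldimethylsilyloxy)-13-(dimethylamino)-3-(methacryloyloxy)germacra-1(10)E,4Z-dien-12,6-olide | C=C(C)C(=O)O[C@H]1C/C=C(C)/C[C@@H](O[Si](C)(C)C(C)(C)C)[C@H]2[C@H](CN(C)C)C(=O)O[C@@H]2/C=C\1C | intermediate
28 | (3S,6R,7R,8R,11R)-13-(dimethylamino)-8-hydroxy-3-(methacryloyloxy)germacra-1(10)E,4Z-dien-12,6-olide | C=C(C)C(=O)O[C@H]1C/C=C(C)/C[C@@H](O)[C@H]2[C@H](CN(C)C)C(=O)O[C@@H]2/C=C\1C | intermediate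
29 | (3S,6R,7R,8R,11R)-8-(angeloyloxy)-13-(dimethylamino)-3-(methacryloyloxy)germacra-1(10)E,4Z-dien-12,6-olide | C=C(C)C(=O)O[C@H]1C/C=C(C)/C[C@@H](OC(=O)/C(C)=C\C)[C@H]2[C@H](CN(C)C)C(=O)O[C@@H]2/C=C\1C | intermediate
30 | (3S,6R,7R,8R,11R)-8-(angeloyloxy)-3-(methacryloyloxy)-13-(trimethylammonio)germacra-1(10)E,4Z-dien-12,6-olide iodide | C=C(C)C(=O)O[C@H]1C/C=C(C)/C[C@@H](OC(=O)/C(C)=C\C)[C@H]2[C@H](C[N+](C)(C)C)C(=O)O[C@@H]2/C=C\1C.[I-] | intermediate (not isolated)
31 | (3S,6R,7R,8R)-8-(angeloyloxy)-3-(methacryloyloxy)germacra-1(10)E,4Z,11(13)-trien-12,6-olide | C=C(C)C(=O)O[C@H]1C/C=C(C)/C[C@@H](OC(=O)/C(C)=C\C)[C@H]2C(=C)C(=O)O[C@@H]2/C=C\1C | intermediate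
32 | (1R,3S,6R,7R,8R,10R)-8-(angeloyloxy)-1,10-epoxy-3-(methacryloyloxy)germacra-4Z,11(13)-dien-12,6-olide (CNP0294228.1) | C=C(C)C(=O)O[C@H]1C[C@H]2O[C@]2(C)C[C@@H](OC(=O)/C(C)=C\C)[C@H]2C(=C)C(=O)O[C@@H]2/C=C\1C | target

## Step count and least certain steps

Total: 24 steps. Longest linear sequence: 23 steps (from 3 through 5, 6 and 10 to 32; the branch from 1 joins at step 4).

Step 4 (key step). The most likely failures are competing 1,2-addition or γ-deprotonation of the butenolide by the hard, hindered carbanion, and loss of the congested enolate by proton transfer before the sparingly soluble iminium salt alkylates it. The fallback separates the two bond formations. From 6 and 2, the conjugate addition is run alone and quenched at −78 °C with NH4Cl to isolate (4S,5S)-5-[(tert-butyldimethylsilyloxy)methyl]-4-{2-[(2-methyl-1,3-dioxolan-2-yl)methyl]-1,3-dithian-2-yl}dihydrofuran-2(3H)-one F1. The enolate is then regenerated with LiN(iPr)2 at −78 °C and aminomethylated with 7, again anti to the C7 substituent, which returns to 10.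

Step 16. Intermolecular coupling or simple carbonyl reduction may outrun cyclisation, the titanium-activated aldehyde may lose its β-silyloxy group, or the coupling may be cis-selective. The other trans diol, (1S,3S,6R,7S,8R,10S,11R)-8-(tert-butyldimethylsilyloxy)-13-(dimethylamino)-1,10-dihydroxy-3-(triethylsilyloxy)germacr-4Z-en-12,6-olide F2, is carried through steps 17 and 18 by way of its cyclic thionocarbonate F3 to the same 25.

Step 6. Facial discrimination may be poor if the catalyst does not distinguish the branched C7 from the neopentyl-type C9 well enough, and the amine may slow the reduction by binding boron. The fallback corrects the configuration afterwards. 11 is reduced without chiral control (NaBH4, CeCl3, MeOH, −78 °C). The unwanted epimer, (3R,4R,5S)-5-[(tert-butyldimethylsilyloxy)methyl]-3-[(dimethylamino)methyl]-4-[(1S)-1-hydroxy-2-(2-methyl-1,3-dioxolan-2-yl)ethyl]dihydrofuran-2(3H)-one F4, is inverted by Mitsunobu esterification (chloroacetic acid, PPh3, DIAD) to the 8R chloroacetate F5. Thiourea with NaHCO3 in ethanol then cleaves the ester and returns to 12.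

Step 10. Conversion may be low, Z selectivity may erode, and the basic ylide may epimerise C6 of the α-acyloxy aldehyde. The fallback builds the haloalkene in two neutral steps. From 15, Ramirez olefination (CBr4, PPh3) should give the 1,1-dibromoalkene (3R,4S,5S)-4-[(1R)-1-(tert-butyldimethylsilyloxy)-2-(2-methyl-1,3-dioxolan-2-yl)ethyl]-5-(2,2-dibromoethenyl)-3-[(dimethylamino)methyl]dihydrofuran-2(3H)-one F6. A Negishi coupling with Me2Zn and PdCl2(DPEphos) is expected to replace only the bromine trans to C6 and give the Z-bromoalkene (3R,4S,5S)-5-[(1Z)-2-bromoprop-1-en-1-yl]-4-[(1R)-1-(tert-butyldimethylsilyloxy)-2-(2-methyl-1,3-dioxolan-2-yl)ethyl]-3-[(dimethylamino)methyl]dihydrofuran-2(3H)-one F7. F7 is formylated as in step 11 at a somewhat higher temperature and returns to 17.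

Step 24. The peracid may attack the other face of C1=C10, or the acid formed may open the epoxide transannularly. The fallback inverts the facial outcome. From 31, NBS in aqueous THF should add bromine from the face the peracid prefers and water anti at the tertiary C10, giving the bromohydrin (1S,3S,6R,7R,8R,10R)-8-(angeloyloxy)-1-bromo-10-hydroxy-3-(methacryloyloxy)germacra-4Z,11(13)-dien-12,6-olide F8. K2CO3 in acetone then closes the epoxide with inversion at C1 and returns to 32.

Step 22. The hindered C8 hydroxyl may acylate slowly, and prolonged heating may isomerise the angeloyl group to the tigloyl group. The fallback builds the Z alkene on the ester. 28 is esterified (DCC, DMAP) with 2-[bis(2,2,2-trifluoroethoxy)phosphoryl]propanoic acid to give the phosphonopropanoate (3S,6R,7R,8R,11R)-8-{2-[bis(2,2,2-trifluoroethoxy)phosphoryl]propanoyloxy}-13-(dimethylamino)-3-(methacryloyloxy)germacra-1(10)E,4Z-dien-12,6-olide F9. A Still–Gennari olefination with acetaldehyde (KN(SiMe3)2, 18-crown-6, THF, −78 °C) should then give the Z ester and return to 29.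

## Further compounds

F1 | step 4 | (4S,5S)-5-[(tert-butyldimethylsilyloxy)methyl]-4-{2-[(2-methyl-1,3-dioxolan-2-yl)methyl]-1,3-dithian-2-yl}dihydrofuran-2(3H)-one | O=C1C[C@H](C2(CC3(C)OCCO3)SCCCS2)[C@@H](CO[Si](C)(C)C(C)(C)C)O1
F2 | step 16 | (1S,3S,6R,7S,8R,10S,11R)-8-(tert-butyldimethylsilyloxy)-13-(dimethylamino)-1,10-dihydroxy-3-(triethylsilyloxy)germacr-4Z-en-12,6-olide | CC[Si](CC)(CC)O[C@H]1C[C@H](O)[C@@](C)(O)C[C@@H](O[Si](C)(C)C(C)(C)C)[C@H]2[C@H](CN(C)C)C(=O)O[C@@H]2/C=C\1C
F3 | step 16 | (1S,3S,6R,7S,8R,10S,11R)-8-(tert-butyldimethylsilyloxy)-13-(dimethylamino)-1,10-(thiocarbonyldioxy)-3-(triethylsilyloxy)germacr-4Z-en-12,6-olide | CC[Si](CC)(CC)O[C@H]1C[C@@H]3OC(=S)O[C@@]3(C)C[C@@H](O[Si](C)(C)C(C)(C)C)[C@H]2[C@H](CN(C)C)C(=O)O[C@@H]2/C=C\1C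
F4 | step 6 | (3R,4R,5S)-5-[(tert-butyldimethylsilyloxy)methyl]-3-[(dimethylamino)methyl]-4-[(1S)-1-hydroxy-2-(2-methyl-1,3-dioxolan-2-yl)ethyl]dihydrofuran-2(3H)-one | O=C1[C@@H](CN(C)C)[C@H]([C@@H](O)CC2(C)OCCO2)[C@@H](CO[Si](C)(C)C(C)(C)C)O1
F5 | step 6 | (1R)-1-{(3R,4R,5S)-5-[(tert-butyldimethylsilyloxy)methyl]-3-[(dimethylamino)methyl]-2-oxotetrahydrofuran-4-yl}-2-(2-methyl-1,3-dioxolan-2-yl)ethyl chloroacetate (descriptors of the ring carbons by priority; geometry as in 12) | O=C1[C@@H](CN(C)C)[C@H]([C@H](OC(=O)CCl)CC2(C)OCCO2)[C@@H](CO[Si](C)(C)C(C)(C)C)O1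
F6 | step 10 | (3R,4S,5S)-4-[(1R)-1-(tert-butyldimethylsilyloxy)-2-(2-methyl-1,3-dioxolan-2-yl)ethyl]-5-(2,2-dibromoethenyl)-3-[(dimethylamino)methyl]dihydrofuran-2(3H)-one | O=C1[C@@H](CN(C)C)[C@H]([C@H](O[Si](C)(C)C(C)(C)C)CC2(C)OCCO2)[C@@H](C=C(Br)Br)O1
F7 | step 10 | (3R,4S,5S)-5-[(1Z)-2-bromoprop-1-en-1-yl]-4-[(1R)-1-(tert-butyldimethylsilyloxy)-2-(2-methyl-1,3-dioxolan-2-yl)ethyl]-3-[(dimethylamino)methyl]dihydrofuran-2(3H)-one | O=C1[C@@H](CN(C)C)[C@H]([C@H](O[Si](C)(C)C(C)(C)C)CC2(C)OCCO2)[C@@H](/C=C(\Br)C)O1
F8 | step 24 | (1S,3S,6R,7R,8R,10R)-8-(angeloyloxy)-1-bromo-10-hydroxy-3-(methacryloyloxy)germacra-4Z,11(13)-dien-12,6-olide | C=C(C)C(=O)O[C@H]1C[C@H](Br)[C@](C)(O)C[C@@H](OC(=O)/C(C)=C\C)[C@H]2C(=C)C(=O)O[C@@H]2/C=C\1C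
F9 | step 22 | (3S,6R,7R,8R,11R)-8-{2-[bis(2,2,2-trifluoroethoxy)phosphoryl]propanoyloxy}-13-(dimethylamino)-3-(methacryloyloxy)germacra-1(10)E,4Z-dien-12,6-olide (both epimers at the phosphonate α-carbon) | C=C(C)C(=O)O[C@H]1C/C=C(C)/C[C@@H](OC(=O)C(C)P(=O)(OCC(F)(F)F)OCC(F)(F)F)[C@H]2[C@H](CN(C)C)C(=O)O[C@@H]2/C=C\1C
A1 | alternative 1 | ten-membered 1(10)E,4E-dienyl C5 triflate with 6-methoxymethoxy, 7-isopropenyl and 8-tert-butyldimethylsilyloxy groups | C1C/C=C(C)/C[C@@H](O[Si](C)(C)C(C)(C)C)[C@@H](C(C)=C)[C@H](OCOC)/C(OS(=O)(=O)C(F)(F)F)=C\1C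
A2 | alternative 2 | cyclic diisopropylsilylene diether of the Z-2-ene-1,4-diol (seven-membered dioxasilacycle joining O3 and O6) | CC1=C[C@H]([C@H](CCOCc2ccccc2)[C@H](O[Si](C)(C)C(C)(C)C)CC2(C)OCCO2)O[Si](C(C)C)(C(C)C)O[C@H]1CCOCc1ccc(OC)cc1
A3 | alternative 3 | ten-membered 1(10)E,4Z-diene fused to the saturated trans 12,6-lactone, with 3-tert-butyldimethylsilyloxy and 8-triethylsilyloxy groups | CC(C)(C)[Si](C)(C)O[C@H]1C/C=C(C)/C[C@@H](O[Si](CC)(CC)CC)[C@H]2CC(=O)O[C@@H]2/C=C\1C
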